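The route rests on cutting the methylene–aryl bond of the shorter chain: the CH2 on C8 of ring A is separated from the phenol ring it is attached to. Ring A carries its C7 hydroxyl next to C8, so an 8-(dimethylaminomethyl) group is a latent ortho-quinone methide (C7=O, C8=CH2). The partner, 4-[2-(benzyloxy)benzyl]phenol, has its para position blocked, so only a carbon ortho to its hydroxyl can add. In one operation the key step unites this two-ring phenol with an (S)-pinocembrin core that already carries the complete three-ring C6 chain. The stereocentre is bought with (S)-pinocembrin; three benzyl ethers fall in the last step.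

Key step: step 9

Remark: C2 comes from purchased (S)-pinocembrin, so every step on the flavanone avoids strong base and hot strong acid, which open the pyranone ring reversibly and would racemise C2; compounds 1, 2, 5, 6 and 12 are taken as commercial.

Step 1
Reactants: 1 2-(benzyloxy)benzaldehyde; 2 [4-(oxan-2-yloxy)phenyl]magnesium bromide (solution in THF)
Product: 3 [2-(benzyloxy)phenyl][4-(oxan-2-yloxy)phenyl]methanol (mixture of diastereomers)
Conditions: THF, 0 °C to rt; then H2O
Reagents that add atoms: none
Why: Grignard addition of the aryl nucleophile to the aldehyde, with the acetal and the benzyl ether inert to the organomagnesium reagent and both stereocentres erased in step 2.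

Step 2
Reactants: 3 [2-(benzyloxy)phenyl][4-(oxan-2-yloxy)phenyl]methanol
Product: 4 4-[2-(benzyloxy)benzyl]phenol
Conditions: Et3SiH, CF3CO2H, CH2Cl2, 0 °C
Reagents that add atoms: none
Why: Ionic hydrogenation, in which the doubly oxygen-stabilised diarylmethyl cation is reduced by the silane while the acid removes the oxanyl acetal and the aryl benzyl ether survives the cold acid.

Step 3
Reactants: 5 1-(benzyloxy)-2-(bromomethyl)benzene; 6 [4-(benzyloxy)-3-formylphenyl]boronic acid
Product: 7 2-(benzyloxy)-5-[2-(benzyloxy)benzyl]benzaldehyde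
Conditions: PdCl2(dppf) (dppf = 1,1'-bis(diphenylphosphino)ferrocene, 3 mol %), Cs2CO3, THF–H2O 10:1, 70 °C
Reagents that add atoms: none
Why: Suzuki–Miyaura coupling of a benzylic bromide with an arylboronic acid, which fixes the new CH2 para to the benzyloxy group and tolerates the aldehyde.

Step 4
Reactants: 7 2-(benzyloxy)-5-[2-(benzyloxy)benzyl]benzaldehyde; 2 [4-(oxan-2-yloxy)phenyl]magnesium bromide
Product: 8 {2-(benzyloxy)-5-[2-(benzyloxy)benzyl]phenyl}[4-(oxan-2-yloxy)phenyl]methanol (mixture of diastereomers)
Conditions: THF, 0 °C to rt; then H2O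
Reagents that add atoms: none
Why: Grignard addition to the ortho-alkoxybenzaldehyde as in step 1, the stereocentres being erased in step 5.

Step 5
Reactants: 8 {2-(benzyloxy)-5-[2-(benzyloxy)benzyl]phenyl}[4-(oxan-2-yloxy)phenyl]methanol
Product: 9 4-{2-(benzyloxy)-5-[2-(benzyloxy)benzyl]benzyl}phenol
Conditions: Et3SiH, CF3CO2H, CH2Cl2, 0 °C
Reagents that add atoms: none
Why: Ionic hydrogenation with acetal cleavage as in step 2, excess silane intercepting the cation before it can alkylate the benzyloxy rings.

Step 6
Reactants: 9 4-{2-(benzyloxy)-5-[2-(benzyloxy)benzyl]benzyl}phenol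
Product: 11 4-{2-(benzyloxy)-5-[2-(benzyloxy)benzyl]benzyl}-2-(hydroxymethyl)phenol, via benzodioxaborinine 10 (not isolated)
Conditions: PhB(OH)2, (CH2O)n, EtCO2H (cat.), toluene, reflux (Dean–Stark); then propane-1,3-diol, THF, rt
Reagents that add atoms: formaldehyde (used as paraformaldehyde), C=O
Why: Phenylboronic acid-templated ortho-hydroxymethylation, in which the aryl boronate delivers formaldehyde only to a carbon ortho to the single free hydroxyl and transesterification with the diol releases the salicyl alcohol.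

Step 7
Reactants: 11 4-{2-(benzyloxy)-5-[2-(benzyloxy)benzyl]benzyl}-2-(hydroxymethyl)phenol; 12 (S)-pinocembrin, (2S)-5,7-dihydroxy-2-phenylchroman-4-one (2.5 equiv)
Product: 13 (2S)-6-(5-{2-(benzyloxy)-5-[2-(benzyloxy)benzyl]benzyl}-2-hydroxybenzyl)-5,7-dihydroxy-2-phenylchroman-4-one
Conditions: ZnCl2, 1,4-dioxane, 90 °C
Reagents that add atoms: none
Why: ZnCl2-mediated dehydration of the salicyl alcohol to its ortho-quinone methide (loss of one water) and Friedel–Crafts-type conjugate addition by ring A, expected to favour C6 (flanked by the chelated C5 hydroxyl and the C7 hydroxyl, the more nucleophilic carbon of 5,7-dihydroxyflavanones as in their direct C-prenylation), with excess 12 limiting double alkylation, the minor C8 isomer removed by chromatography and C2 not involved.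

Step 8
Reactants: 13 (2S)-6-(5-{2-(benzyloxy)-5-[2-(benzyloxy)benzyl]benzyl}-2-hydroxybenzyl)-5,7-dihydroxy-2-phenylchroman-4-one
Product: 14 (2S)-6-(5-{2-(benzyloxy)-5-[2-(benzyloxy)benzyl]benzyl}-2-hydroxybenzyl)-8-[(dimethylamino)methyl]-5,7-dihydroxy-2-phenylchroman-4-one
Conditions: Me2NCH2NMe2 (1.1 equiv), 1,4-dioxane, rt
Reagents that add atoms: bis(dimethylamino)methane, CN(C)CN(C)C
Why: Phenolic Mannich aminomethylation, in which the acidic ring-A phenol activates the aminal and C8 is the only free carbon of the highly nucleophilic ring A, the mono-phenol ring of the side chain reacting only on heating.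

Step 9
Reactants: 14 (2S)-6-(5-{2-(benzyloxy)-5-[2-(benzyloxy)benzyl]benzyl}-2-hydroxybenzyl)-8-[(dimethylamino)methyl]-5,7-dihydroxy-2-phenylchroman-4-one; 4 4-[2-(benzyloxy)benzyl]phenol (5 equiv)
Product: 16 (2S)-8-{5-[2-(benzyloxy)benzyl]-2-hydroxybenzyl}-6-(5-{2-(benzyloxy)-5-[2-(benzyloxy)benzyl]benzyl}-2-hydroxybenzyl)-5,7-dihydroxy-2-phenylchroman-4-one, via ortho-quinone methide 15 (not isolated)
Conditions: toluene–1,4-dioxane, 105 °C, N2 stream (removes Me2NH)
Reagents that add atoms: none
Why: Heating the zwitterionic Mannich base expels dimethylamine (retro-Mannich, E1cB-type) and unveils ortho-quinone methide 15, in which the C7 oxygen of ring A has become a carbonyl and the C8 substituent an exocyclic methylene made strongly electrophilic by cross-conjugation with the C4 ketone; phenol 4 hydrogen-bonds to that carbonyl and adds through a carbon ortho to its hydroxyl (conjugate addition), and tautomerisation of the cyclohexadienone restores both aromatic rings. The closest known reaction type is the thermal generation of ortho-quinone methides from phenolic Mannich bases and their Friedel–Crafts-type capture by phenols to give 2,2'-methylenediphenols. No ring is closed and no stereocentre is formed; C2 is a spectator, and the volatile amine is swept out to keep the medium from becoming basic. The step needs site selectivity on 4 and chemoselectivity for 4 over the substrate itself: the para position of the free phenol of 4 is blocked by its benzyl substituent and its two ortho carbons are equivalent, while its other ring is an ether that does not react without acid. Ring A cannot self-condense because C6 and C8 are both substituted, capture by the free phenol ring of the C6 chain within the same molecule would require an impossibly strained eight-membered metacyclophane, and the excess of 4 outcompetes the same ring of a second molecule.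

Step 10
Reactants: 16 (2S)-8-{5-[2-(benzyloxy)benzyl]-2-hydroxybenzyl}-6-(5-{2-(benzyloxy)-5-[2-(benzyloxy)benzyl]benzyl}-2-hydroxybenzyl)-5,7-dihydroxy-2-phenylchroman-4-one
Product: 17 sarmentosumin D, (2S)-5,7-dihydroxy-8-[2-hydroxy-5-(2-hydroxybenzyl)benzyl]-6-{2-hydroxy-5-[2-hydroxy-5-(2-hydroxybenzyl)benzyl]benzyl}-2-phenylchroman-4-one
Conditions: H2 (1 atm), 10 % Pd/C, EtOAc–MeOH, rt
Reagents that add atoms: none
Why: Catalytic hydrogenolysis of the three aryl benzyl ethers, which under neutral conditions at ambient pressure should leave the chelated ketone, the diarylmethane CH2 groups and the C2 stereocentre untouched.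

Compound list

1 | 2-(benzyloxy)benzaldehyde | O=Cc1ccccc1OCc1ccccc1 | starting material
2 | [4-(oxan-2-yloxy)phenyl]magnesium bromide (racemic acetal) | Br[Mg]c1ccc(OC2CCCCO2)cc1 | starting material
3 | [2-(benzyloxy)phenyl][4-(oxan-2-yloxy)phenyl]methanol (mixture of diastereomers) | OC(c1ccc(OC2CCCCO2)cc1)c1ccccc1OCc1ccccc1 | intermediate
4 | 4-[2-(benzyloxy)benzyl]phenol | Oc1ccc(Cc2ccccc2OCc2ccccc2)cc1 | intermediate
5 | 1-(benzyloxy)-2-(bromomethyl)benzene | BrCc1ccccc1OCc1ccccc1 | starting material
6 | [4-(benzyloxy)-3-formylphenyl]boronic acid | OB(O)c1ccc(OCc2ccccc2)c(C=O)c1 | starting material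
7 | 2-(benzyloxy)-5-[2-(benzyloxy)benzyl]benzaldehyde | O=Cc1cc(Cc2ccccc2OCc2ccccc2)ccc1OCc1ccccc1 | intermediate
8 | {2-(benzyloxy)-5-[2-(benzyloxy)benzyl]phenyl}[4-(oxan-2-yloxy)phenyl]methanol (mixture of diastereomers) | OC(c1ccc(OC2CCCCO2)cc1)c1cc(Cc2ccccc2OCc2ccccc2)ccc1OCc1ccccc1 | intermediate
9 | 4-{2-(benzyloxy)-5-[2-(benzyloxy)benzyl]benzyl}phenol | Oc1ccc(Cc2cc(Cc3ccccc3OCc3ccccc3)ccc2OCc2ccccc2)cc1 | intermediate
10 | 6-{2-(benzyloxy)-5-[2-(benzyloxy)benzyl]benzyl}-2-phenyl-4H-1,3,2-benzodioxaborinine | c1ccccc1B1OCc2cc(Cc3cc(Cc4ccccc4OCc4ccccc4)ccc3OCc3ccccc3)ccc2O1 | intermediate (not isolated)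
11 | 4-{2-(benzyloxy)-5-[2-(benzyloxy)benzyl]benzyl}-2-(hydroxymethyl)phenol | OCc1cc(Cc2cc(Cc3ccccc3OCc3ccccc3)ccc2OCc2ccccc2)ccc1O | intermediate
12 | (S)-pinocembrin, (2S)-5,7-dihydroxy-2-phenylchroman-4-one | O=C1C[C@@H](c2ccccc2)Oc2cc(O)cc(O)c21 | starting material
13 | (2S)-6-(5-{2-(benzyloxy)-5-[2-(benzyloxy)benzyl]benzyl}-2-hydroxybenzyl)-5,7-dihydroxy-2-phenylchroman-4-one | O=C1C[C@@H](c2ccccc2)Oc2cc(O)c(Cc3cc(Cc4cc(Cc5ccccc5OCc5ccccc5)ccc4OCc4ccccc4)ccc3O)c(O)c21 | intermediate
14 | (2S)-6-(5-{2-(benzyloxy)-5-[2-(benzyloxy)benzyl]benzyl}-2-hydroxybenzyl)-8-[(dimethylamino)methyl]-5,7-dihydroxy-2-phenylchroman-4-one | O=C1C[C@@H](c2ccccc2)Oc2c(CN(C)C)c(O)c(Cc3cc(Cc4cc(Cc5ccccc5OCc5ccccc5)ccc4OCc4ccccc4)ccc3O)c(O)c21 | intermediate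
15 | (2S)-6-(5-{2-(benzyloxy)-5-[2-(benzyloxy)benzyl]benzyl}-2-hydroxybenzyl)-5-hydroxy-8-methylidene-2-phenyl-2,3-dihydro-4H-chromene-4,7(8H)-dione (ortho-quinone methide) | O=C1C[C@@H](c2ccccc2)OC2=C1C(O)=C(Cc1cc(Cc3cc(Cc4ccccc4OCc4ccccc4)ccc3OCc3ccccc3)ccc1O)C(=O)C2=C | intermediate (not isolated)
16 | (2S)-8-{5-[2-(benzyloxy)benzyl]-2-hydroxybenzyl}-6-(5-{2-(benzyloxy)-5-[2-(benzyloxy)benzyl]benzyl}-2-hydroxybenzyl)-5,7-dihydroxy-2-phenylchroman-4-one (tri-O-benzyl sarmentosumin D) | O=C1C[C@@H](c2ccccc2)Oc2c(Cc3cc(Cc4ccccc4OCc4ccccc4)ccc3O)c(O)c(Cc3cc(Cc4cc(Cc5ccccc5OCc5ccccc5)ccc4OCc4ccccc4)ccc3O)c(O)c21 | intermediate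
17 | sarmentosumin D | O=C1C[C@@H](c2ccccc2)Oc2c(Cc3cc(Cc4ccccc4O)ccc3O)c(O)c(Cc3cc(Cc4cc(Cc5ccccc5O)ccc4O)ccc3O)c(O)c21 | target

Total step count: 10. Longest linear sequence: 8 steps (steps 3 to 10, from 5 and 6); steps 1 and 2 form the side branch that enters at step 9.

Steps most likely to fail

Step 7. What may go wrong: poor site selectivity on ring A (alkylation at C8 beside C6, and double alkylation), together with slow erosion of C2 by acid-mediated opening of the pyranone ring. The fallback sets out from 12 and comes back at 13. The C7 hydroxyl is silylated selectively (iPr3SiCl, imidazole, DMF, 0 °C; the C5 hydroxyl is chelated to the ketone and should not react) to give (2S)-5-hydroxy-2-phenyl-7-[(triisopropylsilyl)oxy]chroman-4-one F1. In the ZnCl2-mediated union of F1 with 11 (loss of water as in step 7) the only free phenol left to direct the quinone methide is the zinc-bound C5 hydroxyl, whose single free ortho carbon is C6; this should give the 7-O-triisopropylsilyl ether of 13 F2. Bu4NF buffered with AcOH in THF at 0 °C then removes the silyl group and returns 13.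

Step 9. What may go wrong: sluggish loss of the amine, capture of the quinone methide by the free phenol ring of a second molecule of 14 (oligomerisation), or amine-promoted ring opening with loss of configurational integrity at C2 at 105 °C. The fallback sets out from 14 and comes back at 16. N-Methylation with MeI in MeCN at rt gives the benzylic ammonium salt (2S)-6-(5-{2-(benzyloxy)-5-[2-(benzyloxy)benzyl]benzyl}-2-hydroxybenzyl)-5,7-dihydroxy-2-phenyl-8-[(trimethylammonio)methyl]chroman-4-one iodide F3. With solid NaHCO3 and excess 4 in MeCN at 40–50 °C this salt should undergo 1,4-elimination of trimethylamine to the same quinone methide 15, which 4 captures to give 16; this replaces the thermal retro-Mannich by a low-temperature ammonium elimination and leaves no secondary amine in solution.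

Step 10. What may go wrong: over-reduction, that is hydrogenolysis of the benzylic C2–O1 bond to a dihydrochalcone or reduction of the ketone before the third benzyl ether is gone. The fallback sets out from 16 and comes back at 17 with no new compound (F0): non-reductive Lewis-acid debenzylation with BCl3 and pentamethylbenzene as cation scavenger in CH2Cl2 at −78 °C, the benzyl groups ending as benzylpentamethylbenzene.

Further compounds

F1 | step 7 | (2S)-5-hydroxy-2-phenyl-7-[(triisopropylsilyl)oxy]chroman-4-one | O=C1C[C@@H](c2ccccc2)Oc2cc(O[Si](C(C)C)(C(C)C)C(C)C)cc(O)c21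
F2 | step 7 | (2S)-6-(5-{2-(benzyloxy)-5-[2-(benzyloxy)benzyl]benzyl}-2-hydroxybenzyl)-5-hydroxy-2-phenyl-7-[(triisopropylsilyl)oxy]chroman-4-one | O=C1C[C@@H](c2ccccc2)Oc2cc(O[Si](C(C)C)(C(C)C)C(C)C)c(Cc3cc(Cc4cc(Cc5ccccc5OCc5ccccc5)ccc4OCc4ccccc4)ccc3O)c(O)c21
F3 | step 9 | (2S)-6-(5-{2-(benzyloxy)-5-[2-(benzyloxy)benzyl]benzyl}-2-hydroxybenzyl)-5,7-dihydroxy-2-phenyl-8-[(trimethylammonio)methyl]chroman-4-one iodide | O=C1C[C@@H](c2ccccc2)Oc2c(C[N+](C)(C)C)c(O)c(Cc3cc(Cc4cc(Cc5ccccc5OCc5ccccc5)ccc4OCc4ccccc4)ccc3O)c(O)c21.[I-]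
F0 | step 10 | none | none
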